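Resorcinol ring C is made from open-chain carbon, not from an arene. Ring C carries hydroxyls at C3 and C5 and the (R)-2-acyloxypropyl chain at C1; ring carbons C1 and C2 plus that chain are the five carbons of (R)-pent-4-yn-2-ol. A Danheiser benzannulation of the 3-substituted cyclobutenone 9, which already holds fragment B (the (R)-3-hydroxybutanoate linker) as its ester, with (triisopropylsilyloxy)acetylene 16 therefore closes ring C in one operation. It places the oxygens and the chain 1,3,5, delivers the two oxygens differentiated and leaves both stereocentres alone. Ring A then arrives as a benzyl-protected, ketal-masked aroyl chloride, and two mild deprotections complete the target.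

Key step: step 9

Remark on the chemistry: all three stereocentres are (R) and are bought, two of them with hydroxy ester 1; alkyne 16 is not assumed to be purchasable and is made in steps 6 to 8.

Step 1
Reactants: 1 methyl (R)-3-hydroxybutanoate
Product: 2 methyl (R)-3-(tert-butyldimethylsilyloxy)butanoate
Conditions: TBSCl, imidazole, DMF, 0 → 25 °C
Reagents that add atoms: tert-butyldimethylsilyl chloride, CC(C)(C)[Si](C)(C)Cl
Why: Imidazole-promoted O-silylation of a secondary alcohol, which does not involve the stereocentre.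

Step 2
Reactants: 2 methyl (R)-3-(tert-butyldimethylsilyloxy)butanoate
Product: 3 (R)-3-(tert-butyldimethylsilyloxy)butanoic acid
Conditions: LiOH·H2O, THF/MeOH/H2O, 0 → 25 °C; then 1 M HCl to pH 3, 0 °C
Reagents that add atoms: lithium hydroxide (its oxygen becomes the acid OH), [Li+].[OH-]
Why: Saponification of an unhindered methyl ester under cold LiOH, where a β-silyloxy ester should neither eliminate nor lose the silyl group.

Step 3
Reactants: 3 (R)-3-(tert-butyldimethylsilyloxy)butanoic acid; 4 (R)-pent-4-yn-2-ol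
Product: 5 (R)-pent-4-yn-2-yl (R)-3-(tert-butyldimethylsilyloxy)butanoate
Conditions: EDC·HCl, DMAP (cat.), CH2Cl2, 0 → 25 °C
Reagents that add atoms: none
Why: Steglich esterification activates the acid only, so no bond at either carbinol carbon is broken and both centres are retained.

Step 4
Reactants: 5 (R)-pent-4-yn-2-yl (R)-3-(tert-butyldimethylsilyloxy)butanoate; 6 trichloroacetyl chloride
Product: 8 (R)-1-(4,4-dichloro-3-oxocyclobut-1-en-1-yl)propan-2-yl (R)-3-(tert-butyldimethylsilyloxy)butanoate, via dichloroketene 7 (not isolated)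
Conditions: Zn–Cu couple, Et2O/DME, slow addition of 6, 25 °C
Reagents that add atoms: none
Why: Ketene–alkyne (2+2) cycloaddition in which the terminal alkyne CH bonds to the ketene carbonyl carbon, so the chain sits at C3 next to CCl2, while DME ties up ZnCl2 to spare ester and silyl ether.

Step 5
Reactants: 8 (R)-1-(4,4-dichloro-3-oxocyclobut-1-en-1-yl)propan-2-yl (R)-3-(tert-butyldimethylsilyloxy)butanoate
Product: 9 (R)-1-(3-oxocyclobut-1-en-1-yl)propan-2-yl (R)-3-(tert-butyldimethylsilyloxy)butanoate
Conditions: Zn dust, AcOH, TMEDA, EtOH, 0 → 25 °C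
Reagents that add atoms: none
Why: Zinc-mediated reductive dechlorination of an α,α-dichloro ketone, buffered with TMEDA so the strained enone and the ester should not be reduced.

Step 6
Reactants: 10 tetrahydrofuran
Product: 12 triisopropyl(vinyloxy)silane, via lithium ethenolate 11 (not isolated)
Conditions: n-BuLi, THF (reactant and solvent), 25 °C; then TIPSCl, DMPU, 0 → 25 °C
Reagents that add atoms: triisopropylsilyl chloride, CC(C)[Si](Cl)(C(C)C)C(C)C
Why: α-Lithiated THF undergoes (3+2) cycloreversion to ethene and the acetaldehyde enolate, which is O-silylated by the hindered chlorosilane.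

Step 7
Reactants: 12 triisopropyl(vinyloxy)silane
Product: 14 (2-bromovinyloxy)triisopropylsilane (E/Z mixture), via 1,2-dibromoethyl silyl ether 13 (not isolated)
Conditions: Br2, CH2Cl2, −78 °C; then Et3N, −78 → 25 °C
Reagents that add atoms: bromine, BrBr
Why: Bromine addition to the enol ether followed by amine-induced loss of HBr is the classical route to 2-halovinyl ethers, and the bulky silyl group disfavours collapse to bromoacetaldehyde.

Step 8
Reactants: 14 (2-bromovinyloxy)triisopropylsilane (E/Z mixture)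
Product: 16 (triisopropylsilyloxy)acetylene, via lithium silyloxyacetylide 15 (not isolated)
Conditions: LiN(i-Pr)2 (2.2 equiv), THF, −78 °C; then AcOH, −78 °C; distil under reduced pressure
Reagents that add atoms: none
Why: Base-induced dehydrobromination of a 2-bromovinyl ether (the alkoxyacetylene synthesis) gives the ynol ether, held as its acetylide until a cold proton quench, with the hindered amide and silyl group suppressing attack at silicon.

Step 9
Reactants: 9 (R)-1-(3-oxocyclobut-1-en-1-yl)propan-2-yl (R)-3-(tert-butyldimethylsilyloxy)butanoate; 16 (triisopropylsilyloxy)acetylene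
Product: 21 (R)-1-[3-hydroxy-5-(triisopropylsilyloxy)phenyl]propan-2-yl (R)-3-(tert-butyldimethylsilyloxy)butanoate, via vinylketene 17 (not isolated), via 4-vinylcyclobutenone 18 (not isolated), via dienylketene 19 (not isolated), via cyclohexadienone 20 (not isolated)
Conditions: 16 (1.5 equiv), PhMe, 80 → 110 °C, sealed tube, argon
Reagents that add atoms: none
Why: Heat opens cyclobutenone 9 by four-electron electrocyclic ring opening to vinylketene 17, whose ketene C=C undergoes (2+2) cycloaddition with the electron-rich ynol ether 16 to give 18, and a second four-electron opening gives dienylketene 19. Ring C is then closed by thermal six-electron (disrotatory) electrocyclisation between the ketene carbon and the terminal methylene, and cyclohexadienone 20 tautomerises to the phenol. The closest known reaction type is the Danheiser benzannulation of 3-alkylcyclobutenones with silyloxyalkynes, which is this substrate class. No stereocentre is created, and the two existing ones lie outside the reacting π-system and meet only neutral heat. The one selectivity needed is the regiochemistry of the ketene–alkyne union: the unsubstituted, nucleophilic alkyne carbon bonds to the ketene carbonyl carbon, so hydroxyl, silyloxy group and chain must come out 1,3,5 with the two oxygens differentiated. An excess of 16 should keep the vinylketene from acylating the product phenol.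

Step 10
Reactants: 21 (R)-1-[3-hydroxy-5-(triisopropylsilyloxy)phenyl]propan-2-yl (R)-3-(tert-butyldimethylsilyloxy)butanoate
Product: 22 (R)-1-[3,5-bis(benzyloxy)phenyl]propan-2-yl (R)-3-(tert-butyldimethylsilyloxy)butanoate
Conditions: BnBr, CsF, DMF, 25 °C
Reagents that add atoms: benzyl bromide, BrCc1ccccc1
Why: Fluoride cleaves the aryl silyl ether and acts as base for the free phenol, so both oxygens undergo Williamson benzylation while the alkyl silyl ether and the esters should be left at room temperature.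

Step 11
Reactants: 22 (R)-1-[3,5-bis(benzyloxy)phenyl]propan-2-yl (R)-3-(tert-butyldimethylsilyloxy)butanoate
Product: 23 (R)-1-[3,5-bis(benzyloxy)phenyl]propan-2-yl (R)-3-hydroxybutanoate
Conditions: HF·pyridine, pyridine, THF, 0 → 25 °C
Reagents that add atoms: none
Why: Buffered fluoride desilylation removes the secondary silyl ether without touching benzyl ethers or the ester, and the non-basic medium avoids β-elimination.

Step 12
Reactants: 1 methyl (R)-3-hydroxybutanoate
Product: 24 methyl (R)-3-(benzyloxy)butanoate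
Conditions: BnOC(=NH)CCl3, TfOH (cat.), CH2Cl2/cyclohexane, 0 → 25 °C
Reagents that add atoms: benzyl 2,2,2-trichloroacetimidate, N=C(OCc1ccccc1)C(Cl)(Cl)Cl
Why: Acid-catalysed trichloroacetimidate benzylation avoids alkoxide formation, so the β-hydroxy ester should neither eliminate nor racemise.

Step 13
Reactants: 24 methyl (R)-3-(benzyloxy)butanoate
Product: 25 (R)-3-(benzyloxy)-N-methoxy-N-methylbutanamide
Conditions: MeNHOMe·HCl, i-PrMgCl, THF, −20 → 0 °C
Reagents that add atoms: N,O-dimethylhydroxylamine hydrochloride, CNOC.Cl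
Why: Weinreb amide formation by aminolysis of the ester with the chloromagnesium amide at low temperature, which leaves the β-benzyloxy centre untouched.

Step 14
Reactants: 26 methyl 2,4-dihydroxy-6-methylbenzoate
Product: 27 methyl 2,4-bis(benzyloxy)-6-methylbenzoate
Conditions: BnBr, K2CO3, DMF, 60 °C
Reagents that add atoms: benzyl bromide, BrCc1ccccc1
Why: Williamson benzylation of both phenols, with warming needed for the hydrogen-bonded ortho hydroxyl.

Step 15
Reactants: 27 methyl 2,4-bis(benzyloxy)-6-methylbenzoate; 25 (R)-3-(benzyloxy)-N-methoxy-N-methylbutanamide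
Product: 29 methyl 2,4-bis(benzyloxy)-6-[(R)-4-(benzyloxy)-2-oxopentyl]benzoate, via benzylic lithium species 28 (not isolated)
Conditions: 27 (1.5 equiv), LiN(i-Pr)2 (1.5 equiv), THF, −78 °C; then 25 (1.0 equiv), −78 °C; AcOH quench
Reagents that add atoms: none
Why: Lateral lithiation of the ortho-toluate and acylation by the Weinreb amide, whose chelated tetrahedral intermediate holds until the quench and so prevents over-addition.

Step 16
Reactants: 29 methyl 2,4-bis(benzyloxy)-6-[(R)-4-(benzyloxy)-2-oxopentyl]benzoate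
Product: 30 methyl 2,4-bis(benzyloxy)-6-({2-[(R)-2-(benzyloxy)propyl]-1,3-dioxolan-2-yl}methyl)benzoate
Conditions: (TMSOCH2)2, TMSOTf (cat.), CH2Cl2, −78 → −20 °C; pyridine quench
Reagents that add atoms: 1,2-bis(trimethylsilyloxy)ethane, C[Si](C)(C)OCCO[Si](C)(C)C
Why: Noyori ketalisation at low temperature masks the ketone, which later prevents enol lactonisation to an isocoumarin when the acid is activated.

Step 17
Reactants: 30 methyl 2,4-bis(benzyloxy)-6-({2-[(R)-2-(benzyloxy)propyl]-1,3-dioxolan-2-yl}methyl)benzoate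
Product: 31 2,4-bis(benzyloxy)-6-({2-[(R)-2-(benzyloxy)propyl]-1,3-dioxolan-2-yl}methyl)benzoic acid
Conditions: KOH, DMSO/H2O, 80 °C; then aq. KHSO4 to pH 4, 0 °C
Reagents that add atoms: potassium hydroxide (its oxygen becomes the acid OH), [K+].[OH-]
Why: Forcing saponification of the di-ortho-substituted methyl benzoate is tolerated because only ethers and a ketal are present, and cold buffered acidification keeps the dioxolane.

Step 18
Reactants: 31 2,4-bis(benzyloxy)-6-({2-[(R)-2-(benzyloxy)propyl]-1,3-dioxolan-2-yl}methyl)benzoic acid; 23 (R)-1-[3,5-bis(benzyloxy)phenyl]propan-2-yl (R)-3-hydroxybutanoate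
Product: 33 (R)-4-{[(R)-1-[3,5-bis(benzyloxy)phenyl]propan-2-yl]oxy}-4-oxobutan-2-yl 2,4-bis(benzyloxy)-6-({2-[(R)-2-(benzyloxy)propyl]-1,3-dioxolan-2-yl}methyl)benzoate, via acid chloride 32 (not isolated)
Conditions: 31 (1.3 equiv), 1-chloro-N,N,2-trimethylprop-1-en-1-amine (1.25 equiv), CH2Cl2, 0 → 25 °C; then 23, Et3N, DMAP (cat.), CH2Cl2, 25 → 40 °C
Reagents that add atoms: none
Why: The α-chloroenamine makes the acid chloride without HCl (ketal-safe), and the electron-rich hindered aroyl chloride then acylates the secondary alcohol under DMAP catalysis with retention at the carbinol.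

Step 19
Reactants: 33 the dioxolane-protected triester-ether from step 18
Product: 34 (R)-4-{[(R)-1-[3,5-bis(benzyloxy)phenyl]propan-2-yl]oxy}-4-oxobutan-2-yl 2,4-bis(benzyloxy)-6-[(R)-4-(benzyloxy)-2-oxopentyl]benzoate
Conditions: 1 M aq. HCl, THF, 25 → 40 °C
Reagents that add atoms: water, O
Why: Mild aqueous acid hydrolysis of the dioxolane through its oxocarbenium ion should free the ketone while the benzyl ethers and both esters remain.

Step 20
Reactants: 34 the pentabenzyl ether of the target
Product: 35 Hansforester K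
Conditions: H2 (1 atm), Pd(OH)2/C, EtOAc/EtOH, 25 °C
Reagents that add atoms: none
Why: Neutral catalytic hydrogenolysis removes the four aryl benzyl ethers and the one alkyl benzyl ether, and the molecule offers no alkene, benzylic ester C–O bond or aryl ketone to be reduced.

Compound list
1 | methyl (R)-3-hydroxybutanoate | COC(=O)C[C@@H](C)O | starting material
2 | methyl (R)-3-(tert-butyldimethylsilyloxy)butanoate | COC(=O)C[C@@H](C)O[Si](C)(C)C(C)(C)C | intermediate
3 | (R)-3-(tert-butyldimethylsilyloxy)butanoic acid | OC(=O)C[C@@H](C)O[Si](C)(C)C(C)(C)C | intermediate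
4 | (R)-pent-4-yn-2-ol | C#CC[C@@H](C)O | starting material
5 | (R)-pent-4-yn-2-yl (R)-3-(tert-butyldimethylsilyloxy)butanoate | C#CC[C@@H](C)OC(=O)C[C@@H](C)O[Si](C)(C)C(C)(C)C | intermediate
6 | trichloroacetyl chloride | ClC(=O)C(Cl)(Cl)Cl | starting material
7 | dichloroketene (formed in the flask) | ClC(Cl)=C=O | intermediate
8 | (R)-1-(4,4-dichloro-3-oxocyclobut-1-en-1-yl)propan-2-yl (R)-3-(tert-butyldimethylsilyloxy)butanoate | O=C1C=C(C[C@@H](C)OC(=O)C[C@@H](C)O[Si](C)(C)C(C)(C)C)C1(Cl)Cl | intermediate
9 | (R)-1-(3-oxocyclobut-1-en-1-yl)propan-2-yl (R)-3-(tert-butyldimethylsilyloxy)butanoate | O=C1C=C(C[C@@H](C)OC(=O)C[C@@H](C)O[Si](C)(C)C(C)(C)C)C1 | intermediate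
10 | tetrahydrofuran | C1CCOC1 | starting material
11 | lithium ethenolate (formed in the flask) | [Li]OC=C | intermediate
12 | triisopropyl(vinyloxy)silane | C=CO[Si](C(C)C)(C(C)C)C(C)C | intermediate
13 | (1,2-dibromoethoxy)triisopropylsilane, racemic (formed in the flask) | BrCC(Br)O[Si](C(C)C)(C(C)C)C(C)C | intermediate
14 | (2-bromovinyloxy)triisopropylsilane, E/Z mixture | BrC=CO[Si](C(C)C)(C(C)C)C(C)C | intermediate
15 | lithium (triisopropylsilyloxy)acetylide (formed in the flask) | [Li]C#CO[Si](C(C)C)(C(C)C)C(C)C | intermediate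
16 | (triisopropylsilyloxy)acetylene | C#CO[Si](C(C)C)(C(C)C)C(C)C | intermediate
17 | vinylketene: (R)-4-methylidene-6-oxohex-5-en-2-yl (R)-3-(tert-butyldimethylsilyloxy)butanoate (formed in the flask) | O=C=CC(=C)C[C@@H](C)OC(=O)C[C@@H](C)O[Si](C)(C)C(C)(C)C | intermediate
18 | 4-vinylcyclobutenone: (R)-4-[2-oxo-4-(triisopropylsilyloxy)cyclobut-3-en-1-yl]pent-4-en-2-yl (R)-3-(tert-butyldimethylsilyloxy)butanoate, both epimers at the ring CH (formed in the flask) | O=C1C=C(O[Si](C(C)C)(C(C)C)C(C)C)C1C(=C)C[C@@H](C)OC(=O)C[C@@H](C)O[Si](C)(C)C(C)(C)C | intermediate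
19 | dienylketene: (R,5E)-4-methylidene-8-oxo-6-(triisopropylsilyloxy)octa-5,7-dien-2-yl (R)-3-(tert-butyldimethylsilyloxy)butanoate, ketenyl and vinyl groups cis across C5=C6 (formed in the flask) | O=C=C/C(O[Si](C(C)C)(C(C)C)C(C)C)=C\C(=C)C[C@@H](C)OC(=O)C[C@@H](C)O[Si](C)(C)C(C)(C)C | intermediate
20 | cyclohexadienone: (R)-1-[5-oxo-3-(triisopropylsilyloxy)cyclohexa-1,3-dien-1-yl]propan-2-yl (R)-3-(tert-butyldimethylsilyloxy)butanoate (formed in the flask) | O=C1C=C(O[Si](C(C)C)(C(C)C)C(C)C)C=C(C[C@@H](C)OC(=O)C[C@@H](C)O[Si](C)(C)C(C)(C)C)C1 | intermediate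
21 | (R)-1-[3-hydroxy-5-(triisopropylsilyloxy)phenyl]propan-2-yl (R)-3-(tert-butyldimethylsilyloxy)butanoate | Oc1cc(O[Si](C(C)C)(C(C)C)C(C)C)cc(C[C@@H](C)OC(=O)C[C@@H](C)O[Si](C)(C)C(C)(C)C)c1 | intermediate
22 | (R)-1-[3,5-bis(benzyloxy)phenyl]propan-2-yl (R)-3-(tert-butyldimethylsilyloxy)butanoate | O(Cc1ccccc1)c1cc(OCc2ccccc2)cc(C[C@@H](C)OC(=O)C[C@@H](C)O[Si](C)(C)C(C)(C)C)c1 | intermediate
23 | (R)-1-[3,5-bis(benzyloxy)phenyl]propan-2-yl (R)-3-hydroxybutanoate | O(Cc1ccccc1)c1cc(OCc2ccccc2)cc(C[C@@H](C)OC(=O)C[C@@H](C)O)c1 | intermediate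
24 | methyl (R)-3-(benzyloxy)butanoate | COC(=O)C[C@@H](C)OCc1ccccc1 | intermediate
25 | (R)-3-(benzyloxy)-N-methoxy-N-methylbutanamide | CON(C)C(=O)C[C@@H](C)OCc1ccccc1 | intermediate
26 | methyl 2,4-dihydroxy-6-methylbenzoate | COC(=O)c1c(C)cc(O)cc1O | starting material
27 | methyl 2,4-bis(benzyloxy)-6-methylbenzoate | COC(=O)c1c(C)cc(OCc2ccccc2)cc1OCc1ccccc1 | intermediate
28 | methyl 2,4-bis(benzyloxy)-6-(lithiomethyl)benzoate (formed in the flask) | COC(=O)c1c(C[Li])cc(OCc2ccccc2)cc1OCc1ccccc1 | intermediate
29 | methyl 2,4-bis(benzyloxy)-6-[(R)-4-(benzyloxy)-2-oxopentyl]benzoate | COC(=O)c1c(CC(=O)C[C@@H](C)OCc2ccccc2)cc(OCc2ccccc2)cc1OCc1ccccc1 | intermediate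
30 | methyl 2,4-bis(benzyloxy)-6-({2-[(R)-2-(benzyloxy)propyl]-1,3-dioxolan-2-yl}methyl)benzoate | COC(=O)c1c(CC2(C[C@@H](C)OCc3ccccc3)OCCO2)cc(OCc2ccccc2)cc1OCc1ccccc1 | intermediate
31 | 2,4-bis(benzyloxy)-6-({2-[(R)-2-(benzyloxy)propyl]-1,3-dioxolan-2-yl}methyl)benzoic acid | OC(=O)c1c(CC2(C[C@@H](C)OCc3ccccc3)OCCO2)cc(OCc2ccccc2)cc1OCc1ccccc1 | intermediate
32 | 2,4-bis(benzyloxy)-6-({2-[(R)-2-(benzyloxy)propyl]-1,3-dioxolan-2-yl}methyl)benzoyl chloride (formed in the flask) | ClC(=O)c1c(CC2(C[C@@H](C)OCc3ccccc3)OCCO2)cc(OCc2ccccc2)cc1OCc1ccccc1 | intermediate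
33 | (R)-4-{[(R)-1-[3,5-bis(benzyloxy)phenyl]propan-2-yl]oxy}-4-oxobutan-2-yl 2,4-bis(benzyloxy)-6-({2-[(R)-2-(benzyloxy)propyl]-1,3-dioxolan-2-yl}methyl)benzoate | O(Cc1ccccc1)c1cc(OCc2ccccc2)cc(C[C@@H](C)OC(=O)C[C@@H](C)OC(=O)c2c(CC3(C[C@@H](C)OCc4ccccc4)OCCO3)cc(OCc3ccccc3)cc2OCc2ccccc2)c1 | intermediate
34 | (R)-4-{[(R)-1-[3,5-bis(benzyloxy)phenyl]propan-2-yl]oxy}-4-oxobutan-2-yl 2,4-bis(benzyloxy)-6-[(R)-4-(benzyloxy)-2-oxopentyl]benzoate | O(Cc1ccccc1)c1cc(OCc2ccccc2)cc(C[C@@H](C)OC(=O)C[C@@H](C)OC(=O)c2c(CC(=O)C[C@@H](C)OCc3ccccc3)cc(OCc3ccccc3)cc2OCc2ccccc2)c1 | intermediate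
35 | Hansforester K: (R)-4-{[(R)-1-(3,5-dihydroxyphenyl)propan-2-yl]oxy}-4-oxobutan-2-yl 2,4-dihydroxy-6-[(R)-4-hydroxy-2-oxopentyl]benzoate | C[C@H](Cc1cc(O)cc(O)c1)OC(=O)C[C@@H](C)OC(=O)c1c(O)cc(O)cc1CC(=O)C[C@@H](C)O | target

Total step count: 20 steps. Longest linear sequence: 11 steps (steps 1, 2, 3, 4, 5, 9, 10, 11, 18, 19, 20).

Steps most likely to fail

Step 9. The cascade may stall at the vinylcyclobutenone stage, the phenol formed may be acylated by vinylketene that has not yet found the alkyne, or the ynol ether may isomerise to the silylketene before it is consumed. The fallback abandons the annulation and uses a preformed arene; it sets out from acid 3 and rejoins the route at 22, and it also covers a failure to obtain 16. 1-Bromo-3,5-bis(benzyloxy)benzene would be converted with Mg turnings in THF into 3,5-bis(benzyloxy)phenylmagnesium bromide F1. This should open (R)-2-methyloxirane at its CH2 terminus under CuBr·SMe2 catalysis (THF, −30 °C) to give (R)-1-[3,5-bis(benzyloxy)phenyl]propan-2-ol F2 with the stereocentre untouched. Steglich esterification of F2 with 3 (EDC·HCl, DMAP, CH2Cl2) should then give 22 directly.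

Step 18. Activation of the di-ortho-substituted acid may be diverted by participation of a ketal oxygen at the acylium carbon (lactone formation), or acylation may be so slow that base-induced elimination of the β-acyloxy ester takes over. The fallback activates the alcohol instead of the acid; it sets out from 23 and rejoins the route at 33. Dess–Martin oxidation of 23 would give (R)-1-[3,5-bis(benzyloxy)phenyl]propan-2-yl 3-oxobutanoate F3. Hydrogenation of this β-keto ester with RuCl2[(S)-BINAP], a divalent ruthenium catalyst (H2, MeOH), should give under catalyst control (R)-1-[3,5-bis(benzyloxy)phenyl]propan-2-yl (S)-3-hydroxybutanoate F4. Mitsunobu esterification of F4 with acid 31 (PPh3, DIAD, PhMe, 0 → 25 °C) proceeds with inversion and should deliver 33 with the required (R) centre, without any acylium intermediate.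

Step 4. Zinc chloride formed alongside the ketene may cleave the silyl ether (followed by trichloroacetylation), or the alkyne may react sluggishly while dichloroketene oligomerises. The fallback is a metal-free keteniminium route; it sets out from 5 and rejoins the route at 9, bypassing 8 and step 5. N,N-Dimethylacetamide would be activated with Tf2O and 2,4,6-collidine (1,2-dichloroethane, 0 → 80 °C) to N,N-dimethylketeniminium trifluoromethanesulfonate F5. This should add to the alkyne of 5 in a (2+2) cycloaddition of the same regiochemistry to give the cyclobuteniminium salt N-[3-((R)-2-{[(R)-3-(tert-butyldimethylsilyloxy)butanoyl]oxy}propyl)cyclobut-2-en-1-ylidene]-N-methylmethanaminium trifluoromethanesulfonate F6. Hydrolysis of F6 with aqueous NaHCO3 should give 9.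

Further compounds
F1 | step 9 | 3,5-bis(benzyloxy)phenylmagnesium bromide | Br[Mg]c1cc(OCc2ccccc2)cc(OCc2ccccc2)c1
F2 | step 9 | (R)-1-[3,5-bis(benzyloxy)phenyl]propan-2-ol | C[C@@H](O)Cc1cc(OCc2ccccc2)cc(OCc2ccccc2)c1
F3 | step 18 | (R)-1-[3,5-bis(benzyloxy)phenyl]propan-2-yl 3-oxobutanoate | O(Cc1ccccc1)c1cc(OCc2ccccc2)cc(C[C@@H](C)OC(=O)CC(C)=O)c1
F4 | step 18 | (R)-1-[3,5-bis(benzyloxy)phenyl]propan-2-yl (S)-3-hydroxybutanoate | O(Cc1ccccc1)c1cc(OCc2ccccc2)cc(C[C@@H](C)OC(=O)C[C@H](C)O)c1
F5 | step 4 | N,N-dimethylketeniminium trifluoromethanesulfonate | C=C=[N+](C)C.[O-]S(=O)(=O)C(F)(F)F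
F6 | step 4 | N-[3-((R)-2-{[(R)-3-(tert-butyldimethylsilyloxy)butanoyl]oxy}propyl)cyclobut-2-en-1-ylidene]-N-methylmethanaminium trifluoromethanesulfonate | C[N+](C)=C1C=C(C[C@@H](C)OC(=O)C[C@@H](C)O[Si](C)(C)C(C)(C)C)C1.[O-]S(=O)(=O)C(F)(F)F
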